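In the closed flask beta, enzyme, idle complex and spent catalyst always add up to the 5.0 µM charged, so spent catalyst is a bill paid from a fixed purse.

    starting material + enzyme → product + enzyme, rate k1*[starting material]*[enzyme]/(1 + ([starting material]/Km1) + ([starting material]/Ksi1)^2) (Km1 = 0.063 M, Ksi1 = 47 mM, k1 = 2100 M⁻¹ min⁻¹)
    enzyme + product → spent catalyst (k2 = 0.11 M⁻¹ min⁻¹)
    enzyme + added ligand ⇌ idle complex (K3 = 1.7 × 10⁵ M⁻¹, k3 = 560 M⁻¹ min⁻¹)

| flask | starting material | enzyme | added ligand | time | remark |
|---|---|---|---|---|---|
| eta | 0.050 M (fed, over 7.50 h) | 5.0 µM | 10 µM | 15 h | a stirred flask in which starting material is dosed at a steady rate over 7.50 h without added volume, worked up at 15 h |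
| beta | 0.050 M | 5.0 µM | 10 µM | 15 h | a closed flask charged with all of it at once and left for 15 h |
| zeta | 0.050 M | 5.0 µM | 10 µM |  | one stirred flow tank at steady state, fed with the mixture as stated, mean residence time 15 h |

- order of the set-ups by the amount of product at the outlet or at the end, in percent of the starting material put in, highest first (eta / beta / zeta)
- amount of product at the outlet or at the end, in percent of the starting material put in, eta
- amount of product at the outlet or at the end, in percent of the starting material put in, beta
- amount of product at the outlet or at the end, in percent of the starting material put in, zeta

- the stated concentrations are those of everything mixed, before any reaction; amounts are the same in each set-up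
- the feed brings no volume worth counting
- run time (eta): 15 h

I must choose how to charge the next run, so I compare two rates at one moment. Let A be starting material, P product, E free enzyme, D the denominator of the first rate law, kf the first step's constant and kd the constant of the step that makes spent catalyst. The first step makes product at kf·A·E/D, and the loss step spends enzyme at kd·E·P. Their ratio, the price kd·P·D/(kf·A), is enzyme lost per product made. It holds neither E nor time, so at a given A and P the ligand changes the clock and not the price.

In beta the price climbs as P replaces A. At 90.0% of the charge turned to product, the price summed along beta comes to 5.00 µM. That sum is the enzyme bill, the spent catalyst owed at a given share turned. It is about the whole charge, so I take that share as beta's ceiling.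

The tank zeta pays the outlet price on all its product, and the same share there costs 23.1 µM, more than the charge. While the dose goes in, eta holds less A beside the same P than beta does, so its price is higher. Full enzyme at the starting pace gets through 3.23 lifetimes of A in 15 h, and the ligand cuts that, its binding constant times its charge being 1.70. I therefore expect beta below its ceiling, with eta behind it and zeta last, and I charge all at once. This reckoning gives ceilings, not yields.

The forecast gives beta > eta > zeta, with eta 73%, beta 83% and zeta 55%: “the closed flask does best by using the enzyme at full strength before much is lost”.

The flasks give beta > eta > zeta: beta 80.5%, eta 72.1%, zeta 55.1%. Left for 150 h, beta reaches 90.0%. At its 15 h reading, beta's bill is 3.29 µM, less than the 5.00 µM owed at 90.0%. In zeta, with 0.0224 M of starting material in the tank, the bill at its reading is 2.81 µM.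

The numbers of this flask were set for the occasion; no experiment stands behind them.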